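## Structural features

The target is a 2-hydroxybenzophenone. Ring A is a 1,2,4,5-tetrasubstituted benzene with a methoxy group at C1, a hydroxyl at C3, the ketone carbon at C4 and a saturated three-carbon chain (Cα, Cβ, Cγ) at C6. The ketone joins ring A to ring B (4-hydroxyphenyl), and Cγ carries ring C (a second 4-hydroxyphenyl). The molecule has no stereocentre, so any stereocentre made on the way has to be erased again. The sensitive groups are three phenols of different character (C3–OH chelated to the carbonyl, the ring B hydroxyl para to the carbonyl, the ordinary ring C hydroxyl) and a diaryl ketone that can be over-reduced under hydrogenolysis. The difficulty is one of order, not of skeleton: four different substituents must be placed correctly on ring A, four phenolic oxygens must be told apart so that only O1 is methylated, and the chain must be attached ortho to O1 and meta to the carbonyl. The feature used is the ortho relation of O1 (on C1) and the chain (on C6): the sequence O1–C1–C6–Cα–Cβ–Cγ(ring C) is a 2-arylchroman lacking only the O1–Cγ bond. With that bond drawn in, ring A, the chain and ring C become a flavan, which is the [4+2] adduct of an ortho-quinone methide (O1=C1–C6=Cα) and a styrene (Cβ=Cγ).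

## Logic of the disconnections

16 ⇒ 15. The two O–Si bonds on the ring B and ring C oxygens are cut (forward: fluoride desilylation). These phenols must stay masked until O1 has been methylated, otherwise several hydroxyls would compete for the alkylating agent. The gain is that 15 has only the inert, chelated C3 hydroxyl free. The demand is a desilylation mild enough for a polyphenolic ketone, which buffered fluoride meets.

15 ⇒ 14. The O1–CH3 bond is cut. O1 is the ring oxygen of the pyran in 13, so it cannot carry its methyl group before the ring is opened. The gain is that 14 is the direct ring-opened form of 13. The forward alkylation must choose O1 over the C3 hydroxyl; the hydrogen bond of C3–OH to the ketone and the higher acidity of the para-acyl phenol O1–H provide the bias.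

14 ⇒ 13. Retrosynthetically the O1–Cγ bond and the O–benzyl bond at C3 are re-formed (forward: both benzylic C–O bonds are hydrogenolysed in one operation). Closing O1–Cγ turns the open chain into a ring that a cycloaddition can make, and the benzyl group on O3 is chosen because it leaves under the same conditions. The gain is that the chain and both of its attachments are encoded in one chroman ring whose single stereocentre is of no consequence. The demand is a hydrogenolysis that stops at the two C–O bonds and spares the diaryl ketone and the silyl ethers.

13 ⇒ 11 + 3 (through 12). The Cα–Cβ and O1–Cγ bonds are cut together, a retro hetero-Diels–Alder reaction. This divides the molecule into two pieces of similar size and builds the three-carbon link from a one-carbon handle on ring A and a vinyl group on ring C. The forward step requires 12 to be generated from 11 in the presence of excess 3. O3 must be blocked so that loss of water can only give the ortho and not the para quinone methide, and the polarisation of both partners must direct the aryl group to C2 of the chroman.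

11 ⇒ 10 ⇒ 9. The two C–O bonds of an isopropylidene acetal are re-formed and the ketone is taken back to a carbinol. The salicyl alcohol unit tolerates neither an aryllithium nor MnO2, and one acetal masks both hydroxyls at the cost of one step on and one step off. The carbinol oxidation level lets ring B enter as an aldehyde. The demand is that oxidation precedes unmasking, so that only one oxidisable benzylic alcohol is exposed, and that the hydrolysis neither removes the aryl silyl ether nor ionises the freed benzylic alcohol.

9 ⇒ 7 + 2 (through 8). The bond between C4 of ring A and the carbinol carbon is cut. C4 is para to O1 and ortho to O3, the position where electrophilic bromination places a halogen, and halogen–lithium exchange makes it the nucleophile. The partner 2 is also the precursor of 3, so one intermediate supplies ring B and ring C. The demand is an exchange at −78 °C that is faster than any attack on the benzyl ether or the acetal.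

7 ⇒ 6 ⇒ 5 ⇒ 4. The acetal C–O bonds, the benzylic C–H bond (aldehyde reduction) and the C–Br bond are removed in turn. Reducing the aldehyde before any ketone exists removes the need to discriminate two carbonyl groups later. The sequence ends at 4, in which O3 is already benzylated and O1–H is free. The demand is regioselective bromination para to the free hydroxyl.

3 ⇒ 2 ⇒ 1. The vinyl C=C bond is cut (Wittig methylenation) and then the O–Si bond. Both are routine, and the silyl ether only has to survive a phosphorus ylide.

## Other disconnections considered

Alternative 1: The cut removes ring B. In the forward key step the 3-formylchromone A2 (6-{3-[4-(benzyloxy)phenyl]propyl}-7-methoxy-4-oxo-4H-chromene-3-carbaldehyde) would react with the bis-nucleophile dimethyl 3-oxopentanedioate A3. Conjugate addition at C2, opening of the pyranone and intramolecular Knoevenagel condensation on the formyl group would give the benzophenone A1.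
- In its favour: it needs no metal, and it makes ring B, the ketone and the free C3 hydroxyl in one operation. The C1 methoxy group can be carried from the start, so no selective methylation is needed. On this point it is better than the chosen plan.
- Against it: ring B arrives with two ester groups that the target lacks, and removing them means hydrolysis and a double decarboxylation of a salicylic-acid-type diacid under forcing heat. The diarylpropane chain is not addressed at all, so A2 must already contain it and a second strategy is needed for the chain.
- Comparison: on structure it solves the ketone and ring B but not the chain, whereas the chosen plan solves the chain and brings in ring B by a simple carbonyl addition. On mechanism the two are equal, both being domino sequences driven by formation of an aromatic ring. On step economy the chosen plan is shorter, since A1 still needs three further operations and A2 a longer preparation.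

Alternative 2: The cut excises Cβ as a one-carbon unit, leaving the (E)-stilbene A5 that joins ring A and ring C. A zinc carbenoid of the Furukawa type, activated by a fluorinated carboxylic acid, would transfer a methylene group to A5 and give the trans-cyclopropane A4. Catalytic hydrogenolysis would then break the bond between the two aryl-bearing carbons together with the three benzyl ethers and lead directly to 16.
- In its favour: the endgame is one operation instead of three, and the C1 methoxy group is present from the start. On both points it is better than the chosen plan.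
- Against it: electrophilic zinc carbenoids add sluggishly to conjugated, hindered stilbenes; the Lewis-basic ketone and ethers can bind zinc; the dialkylzinc reagent is pyrophoric. Opening a diarylcyclopropane needs more forcing hydrogenation than a benzylic C–O bond, so the ketone is at greater risk than in the chosen plan.
- Comparison: both plans form two skeletal bonds in the key step and create stereocentres only to destroy them, so they are equal there. The alternative needs two C–C bond-forming events for the chain (stilbene synthesis and cyclopropanation) against one cycloaddition in the chosen plan. Overall step count would be similar.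

Alternative 3: The cut goes through ring A at C3–C4 and C5–C6. The vinylketene acetal diene A7 and the ynone A8 would undergo a Diels–Alder reaction; elimination of the alkoxy group and loss of the silyl group would aromatise the adduct to the bis-silyl ether A6, and desilylation would give 16.
- In its favour: it is the most convergent of the four plans. One cycloaddition places all four substituents of ring A, the methoxy and hydroxyl groups are differentiated by construction, the ketone never meets a hydrogenation catalyst, and only one step follows the key step. On convergence and on the length of the endgame it is better than the chosen plan.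
- Against it: such oxygenated silyl ketene acetal dienes are moisture-sensitive and form as mixtures of double-bond isomers. The alkyl group at the diene terminus lowers reactivity and can disfavour the s-cis conformer. Terminal aryl ynones tend to polymerise and to undergo conjugate addition instead of cycloaddition. Making A7 needs a strong base in the presence of an aryl silyl ether.
- Comparison: both key steps are [4+2] reactions with aromatisation as driving force. The alternative is shorter on paper. The chosen plan is kept because all of its intermediates are stable aromatic compounds and its selectivity rests on classical effects (para-bromination, chelation).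

Key step: step 9

Assumption: 4-(benzyloxy)-2-hydroxybenzaldehyde 4 is taken as a catalogue compound (it is also the mono-benzylation product of 2,4-dihydroxybenzaldehyde); the substitution patterns of 11, 13 and 16 were cross-checked atom by atom and agree, so no connectivity was corrected and only the order of reduction, acylation and masking was redesigned.

## Steps

Step 1
Reactants: 1 4-hydroxybenzaldehyde
Product: 2 4-(triisopropylsilyloxy)benzaldehyde
Conditions: TIPSCl, imidazole, DMF, rt
Reagents that add atoms: chlorotriisopropylsilane, CC(C)[Si](Cl)(C(C)C)C(C)C
Why: Imidazole-assisted O-silylation of a phenol; the bulky triisopropylsilyl ether is chosen because it must survive an ylide, an aryllithium, dilute acid, 170 °C, hydrogenation and carbonate base before fluoride removes it.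

Step 2
Reactants: 2 4-(triisopropylsilyloxy)benzaldehyde
Product: 3 4-(triisopropylsilyloxy)styrene
Conditions: Ph3PCH3Br, KOt-Bu, THF, 0 °C; then 2, 0 °C → rt
Reagents that add atoms: methyltriphenylphosphonium bromide, C[P+](c1ccccc1)(c1ccccc1)c1ccccc1.[Br-]
Why: Wittig methylenation of an aromatic aldehyde; the ylide is pre-formed so that no free alkoxide meets the aryl silyl ether.

Step 3
Reactants: 4 4-(benzyloxy)-2-hydroxybenzaldehyde
Product: 5 4-(benzyloxy)-5-bromo-2-hydroxybenzaldehyde
Conditions: NBS, MeCN, 0 °C → rt, dark
Reagents that add atoms: N-bromosuccinimide, O=C1CCC(=O)N1Br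
Why: Electrophilic aromatic bromination; C5 is para to the free hydroxyl, ortho to the benzyloxy group and meta to the aldehyde, whereas C3 is flanked by two oxygens, so substitution should go to C5.

Step 4
Reactants: 5 4-(benzyloxy)-5-bromo-2-hydroxybenzaldehyde
Product: 6 5-(benzyloxy)-4-bromo-2-(hydroxymethyl)phenol
Conditions: NaBH4, THF–MeOH, 0 °C
Reagents that add atoms: none
Why: Hydride reduction of a salicylaldehyde to the salicyl alcohol; done here, before any ketone is present, it needs no chemoselectivity between two carbonyl groups.

Step 5
Reactants: 6 5-(benzyloxy)-4-bromo-2-(hydroxymethyl)phenol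
Product: 7 7-(benzyloxy)-6-bromo-2,2-dimethyl-4H-1,3-benzodioxine
Conditions: Me2C(OMe)2, PPTS (cat.), acetone, rt → 40 °C
Reagents that add atoms: 2,2-dimethoxypropane, COC(C)(C)OC
Why: Acid-catalysed transacetalisation ties the phenolic and benzylic hydroxyls into one six-membered isopropylidene acetal, a standard mask for salicyl alcohols that tolerates organolithium reagents; the mild acid and excess acetal donor should outpace ionisation of the electron-rich benzylic alcohol.

Step 6
Reactants: 7 7-(benzyloxy)-6-bromo-2,2-dimethyl-4H-1,3-benzodioxine; 2 4-(triisopropylsilyloxy)benzaldehyde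
Product: 9 (±)-[7-(benzyloxy)-2,2-dimethyl-4H-1,3-benzodioxin-6-yl][4-(triisopropylsilyloxy)phenyl]methanol, via aryllithium 8 (not isolated)
Conditions: n-BuLi, THF, −78 °C; then 2, −78 → 0 °C; aq. NH4Cl
Reagents that add atoms: none
Why: Bromine–lithium exchange followed by 1,2-addition of the aryllithium to an aldehyde; exchange at −78 °C is much faster than deprotonation of the benzyl ether or the acetal, and the carbinol stereocentre is formed racemic without consequence because step 7 removes it.

Step 7
Reactants: 9 (±)-[7-(benzyloxy)-2,2-dimethyl-4H-1,3-benzodioxin-6-yl][4-(triisopropylsilyloxy)phenyl]methanol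
Product: 10 [7-(benzyloxy)-2,2-dimethyl-4H-1,3-benzodioxin-6-yl][4-(triisopropylsilyloxy)phenyl]methanone
Conditions: MnO2 (activated, excess), CH2Cl2, rt
Reagents that add atoms: none
Why: MnO2 oxidation of a doubly benzylic carbinol to the diaryl ketone; the only other benzylic oxygen is locked in the acetal, so no second oxidation can occur.

Step 8
Reactants: 10 [7-(benzyloxy)-2,2-dimethyl-4H-1,3-benzodioxin-6-yl][4-(triisopropylsilyloxy)phenyl]methanone
Product: 11 [2-(benzyloxy)-4-hydroxy-5-(hydroxymethyl)phenyl][4-(triisopropylsilyloxy)phenyl]methanone
Conditions: 1 M aq. HCl, THF, rt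
Reagents that add atoms: none
Why: Acid-catalysed acetal hydrolysis; the para-acyl phenoxide is a good leaving group, so cleavage should be easy under conditions that leave the aryl triisopropylsilyl ether and the benzyl ether intact, and the aroyl group damps ionisation of the freed benzylic alcohol.

Step 9
Reactants: 11 [2-(benzyloxy)-4-hydroxy-5-(hydroxymethyl)phenyl][4-(triisopropylsilyloxy)phenyl]methanone; 3 4-(triisopropylsilyloxy)styrene
Product: 13 (±)-{7-(benzyloxy)-2-[4-(triisopropylsilyloxy)phenyl]-3,4-dihydro-2H-chromen-6-yl}[4-(triisopropylsilyloxy)phenyl]methanone, via ortho-quinone methide 12 (not isolated)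
Conditions: 3 (4 equiv), BHT (cat.), 1,2-dichlorobenzene, 170 °C, sealed tube, Ar
Reagents that add atoms: none
Why: On heating, the phenolic hydroxyl of 11, hydrogen-bonded to the neighbouring hydroxymethyl group, passes on its proton as water leaves, and this thermal 1,4-dehydration gives ortho-quinone methide 12; a para-quinone methide cannot form because the para oxygen is benzylated. 12 is an electron-poor 1-oxadiene (O1=C1–C6=Cα), made more electrophilic by the aroyl group, and it should combine with the electron-rich styrene 3 in an inverse-electron-demand hetero-Diels–Alder reaction that is concerted but asynchronous, Cα–Cβ bonding running ahead of O1–Cγ bonding. The closest known reaction type is the thermal generation of ortho-quinone methides from 2-hydroxybenzyl alcohols and their trapping by styrenes to give 2-arylchromans. The dihydropyran ring is closed by the intermolecular [4+2] cycloaddition itself, both ring bonds arising in one event, and the return of aromaticity to ring A makes the addition irreversible. The one new stereocentre, C2 of the chroman, is formed without any controlling element, so 13 is racemic, which is acceptable because step 10 destroys this centre. The step needs regioselectivity: the largest LUMO coefficient of 12 lies on the exocyclic methylene and the largest HOMO coefficient of 3 on the terminal vinyl carbon, and the positive charge developing at Cγ is stabilised by the 4-silyloxyphenyl group, so the 2-aryl and not the 3-aryl chroman should result. It also needs chemoselectivity for capture of 12 over its self-condensation and over polymerisation of 3, which the excess of 3, the radical inhibitor and the thermal reversibility of phenol adducts of 12 are meant to secure.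

Step 10
Reactants: 13 (±)-{7-(benzyloxy)-2-[4-(triisopropylsilyloxy)phenyl]-3,4-dihydro-2H-chromen-6-yl}[4-(triisopropylsilyloxy)phenyl]methanone
Product: 14 [2,4-dihydroxy-5-{3-[4-(triisopropylsilyloxy)phenyl]propyl}phenyl][4-(triisopropylsilyloxy)phenyl]methanone
Conditions: H2 (1–3 atm), Pd/C (10 wt% Pd), EtOAc–EtOH, rt, monitored
Reagents that add atoms: none
Why: Catalytic hydrogenolysis of two benzylic C–O bonds: the benzyl ether, and the O1–C2 bond of the flavan, which is benzylic to the electron-rich ring C and has a para-acyl phenoxide as leaving group. The stereocentre is erased, and the chelated, triply donor-substituted ketone should be reduced much more slowly than either C–O bond under neutral conditions.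

Step 11
Reactants: 14 [2,4-dihydroxy-5-{3-[4-(triisopropylsilyloxy)phenyl]propyl}phenyl][4-(triisopropylsilyloxy)phenyl]methanone
Product: 15 [2-hydroxy-4-methoxy-5-{3-[4-(triisopropylsilyloxy)phenyl]propyl}phenyl][4-(triisopropylsilyloxy)phenyl]methanone
Conditions: MeI (1.2 equiv), K2CO3 (1.1 equiv), dry acetone, rt → 40 °C
Reagents that add atoms: iodomethane, CI
Why: Williamson ether synthesis with site selectivity from chelation: the hydroxyl para to the carbonyl is the more acidic and its phenoxide is free, whereas the ortho hydroxyl is held in a hydrogen bond to the ketone, as in the classical 4-O-alkylation of 2,4-dihydroxyaryl ketones; dry acetone and a near-stoichiometric amount of base protect the silyl ethers.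

Step 12
Reactants: 15 [2-hydroxy-4-methoxy-5-{3-[4-(triisopropylsilyloxy)phenyl]propyl}phenyl][4-(triisopropylsilyloxy)phenyl]methanone
Product: 16 (4-hydroxyphenyl){2-hydroxy-5-[3-(4-hydroxyphenyl)propyl]-4-methoxyphenyl}methanone
Conditions: Bu4NF, AcOH, THF, 0 °C → rt
Reagents that add atoms: none
Why: Fluoride-induced cleavage of both aryl silyl ethers, driven by the strength of the Si–F bond; buffering with acetic acid keeps the liberated phenols protonated.

## Compound list

1 | 4-hydroxybenzaldehyde | O=Cc1ccc(O)cc1 | starting material
2 | 4-(triisopropylsilyloxy)benzaldehyde | O=Cc1ccc(O[Si](C(C)C)(C(C)C)C(C)C)cc1 | intermediate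
3 | 4-(triisopropylsilyloxy)styrene | C=Cc1ccc(O[Si](C(C)C)(C(C)C)C(C)C)cc1 | intermediate
4 | 4-(benzyloxy)-2-hydroxybenzaldehyde | O=Cc1ccc(OCc2ccccc2)cc1O | starting material
5 | 4-(benzyloxy)-5-bromo-2-hydroxybenzaldehyde | O=Cc1cc(Br)c(OCc2ccccc2)cc1O | intermediate
6 | 5-(benzyloxy)-4-bromo-2-(hydroxymethyl)phenol | OCc1cc(Br)c(OCc2ccccc2)cc1O | intermediate
7 | 7-(benzyloxy)-6-bromo-2,2-dimethyl-4H-1,3-benzodioxine | CC1(C)OCc2cc(Br)c(OCc3ccccc3)cc2O1 | intermediate
8 | [7-(benzyloxy)-2,2-dimethyl-4H-1,3-benzodioxin-6-yl]lithium (not isolated) | [Li]c1cc2c(cc1OCc1ccccc1)OC(C)(C)OC2 | intermediate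
9 | (±)-[7-(benzyloxy)-2,2-dimethyl-4H-1,3-benzodioxin-6-yl][4-(triisopropylsilyloxy)phenyl]methanol (racemic) | OC(c1ccc(O[Si](C(C)C)(C(C)C)C(C)C)cc1)c1cc2c(cc1OCc1ccccc1)OC(C)(C)OC2 | intermediate
10 | [7-(benzyloxy)-2,2-dimethyl-4H-1,3-benzodioxin-6-yl][4-(triisopropylsilyloxy)phenyl]methanone | O=C(c1ccc(O[Si](C(C)C)(C(C)C)C(C)C)cc1)c1cc2c(cc1OCc1ccccc1)OC(C)(C)OC2 | intermediate
11 | [2-(benzyloxy)-4-hydroxy-5-(hydroxymethyl)phenyl][4-(triisopropylsilyloxy)phenyl]methanone | OCc1cc(C(=O)c2ccc(O[Si](C(C)C)(C(C)C)C(C)C)cc2)c(OCc2ccccc2)cc1O | intermediate
12 | 3-(benzyloxy)-6-methylidene-4-[4-(triisopropylsilyloxy)benzoyl]cyclohexa-2,4-dien-1-one (ortho-quinone methide, not isolated) | C=C1C=C(C(=O)c2ccc(O[Si](C(C)C)(C(C)C)C(C)C)cc2)C(OCc2ccccc2)=CC1=O | intermediate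
13 | (±)-{7-(benzyloxy)-2-[4-(triisopropylsilyloxy)phenyl]-3,4-dihydro-2H-chromen-6-yl}[4-(triisopropylsilyloxy)phenyl]methanone (racemic) | O=C(c1ccc(O[Si](C(C)C)(C(C)C)C(C)C)cc1)c1cc2c(cc1OCc1ccccc1)OC(c1ccc(O[Si](C(C)C)(C(C)C)C(C)C)cc1)CC2 | intermediate
14 | [2,4-dihydroxy-5-{3-[4-(triisopropylsilyloxy)phenyl]propyl}phenyl][4-(triisopropylsilyloxy)phenyl]methanone | O=C(c1ccc(O[Si](C(C)C)(C(C)C)C(C)C)cc1)c1cc(CCCc2ccc(O[Si](C(C)C)(C(C)C)C(C)C)cc2)c(O)cc1O | intermediate
15 | [2-hydroxy-4-methoxy-5-{3-[4-(triisopropylsilyloxy)phenyl]propyl}phenyl][4-(triisopropylsilyloxy)phenyl]methanone | COc1cc(O)c(C(=O)c2ccc(O[Si](C(C)C)(C(C)C)C(C)C)cc2)cc1CCCc1ccc(O[Si](C(C)C)(C(C)C)C(C)C)cc1 | intermediate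
16 | (4-hydroxyphenyl){2-hydroxy-5-[3-(4-hydroxyphenyl)propyl]-4-methoxyphenyl}methanone (achiral) | COc1cc(O)c(C(=O)c2ccc(O)cc2)cc1CCCc1ccc(O)cc1 | target

## Step count and least certain steps

Total step count: 12. Longest linear sequence: 10 steps (steps 3 to 12, from 4); steps 1 and 2 form the short convergent branch that supplies 2 and 3.

**Step 9 (key step).** The most likely failure is self-condensation of the transient quinone methide and thermal polymerisation of the styrene outrunning the cycloaddition. The aroyl group para to the phenolic oxygen makes the dehydration demanding, so a high temperature is unavoidable. The fallback makes the chain by olefination and needs no cycloaddition. It sets out from 11 and returns at 14. Oxidation of 11 with MnO2 in CH2Cl2 would give 4-(benzyloxy)-2-hydroxy-5-[4-(triisopropylsilyloxy)benzoyl]benzaldehyde F1. Separately, commercial 4-(2-bromoethyl)phenol would be silylated (TIPSCl, imidazole) to [4-(2-bromoethyl)phenoxy]triisopropylsilane F2 and heated with PPh3 to give triphenyl{2-[4-(triisopropylsilyloxy)phenyl]ethyl}phosphonium bromide F3. Wittig olefination of F1 with an excess of the ylide from F3 (NaHMDS, THF) should take place at the aldehyde only, because the hindered diaryl ketone is deactivated by the para phenoxide. It would give [2-(benzyloxy)-4-hydroxy-5-{3-[4-(triisopropylsilyloxy)phenyl]prop-1-en-1-yl}phenyl][4-(triisopropylsilyloxy)phenyl]methanone F4 as a mixture of alkene isomers. Mild hydrogenation (H2, 1 atm, Pd/C, EtOAc) would saturate the alkene and remove the benzyl group, which gives 14.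

**Step 10.** The most likely failure is over-reduction of the diaryl ketone while the slower of the two cleavages, the opening of the pyran ring, is still incomplete; the ring C–O bond is a secondary cyclic ether and may need longer contact with the catalyst than the benzyl ether. The fallback replaces catalytic hydrogenation by ionic hydrogenation. It sets out from 13 and returns at 15. Et3SiH and CF3CO2H in CH2Cl2 at 0 °C should ionise the O1–C2 bond (cation stabilised by the 4-silyloxyphenyl group, acyl phenol as leaving group) and deliver hydride, giving [2-(benzyloxy)-4-hydroxy-5-{3-[4-(triisopropylsilyloxy)phenyl]propyl}phenyl][4-(triisopropylsilyloxy)phenyl]methanone F5 with the benzyl ether intact. Methylation of its only free hydroxyl (MeI, K2CO3, acetone) would give [2-(benzyloxy)-4-methoxy-5-{3-[4-(triisopropylsilyloxy)phenyl]propyl}phenyl][4-(triisopropylsilyloxy)phenyl]methanone F6. Chelation-assisted debenzylation with BCl3 and pentamethylbenzene in CH2Cl2 at −78 °C would then give 15. This variant also removes the selectivity question of step 11.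

**Step 11.** The most likely failure is erosion of site selectivity, that is a second methylation at the chelated C3 hydroxyl when the reaction is pushed to full conversion. The fallback sets out from 14 and returns at 15. Exhaustive methylation (excess MeI, K2CO3, acetone, reflux) would give [2,4-dimethoxy-5-{3-[4-(triisopropylsilyloxy)phenyl]propyl}phenyl][4-(triisopropylsilyloxy)phenyl]methanone F7. BCl3 in CH2Cl2 (−78 → 0 °C) would then cleave only the methyl ether ortho to the carbonyl, through the boron chelate, and give 15. Partial loss of a silyl group at this point would be harmless, since step 12 removes both.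

**Step 8.** The most likely failure is acid-promoted ionisation of the freed benzylic alcohol, which is activated by the para benzyloxy and ortho hydroxyl groups, leading to self-alkylation; slow loss of the ring B silyl ether is a second possibility. The fallback dispenses with the acetal and changes the order of events. It sets out from 6 and returns at 13. Heating 6 with 3 under the conditions of step 9 would give (±)-{4-[7-(benzyloxy)-6-bromo-3,4-dihydro-2H-chromen-2-yl]phenoxy}triisopropylsilane F8; the quinone methide here lacks the aroyl group and should form more easily. Bromine–lithium exchange (n-BuLi, THF, −78 °C) and addition to 2 would give {7-(benzyloxy)-2-[4-(triisopropylsilyloxy)phenyl]-3,4-dihydro-2H-chromen-6-yl}[4-(triisopropylsilyloxy)phenyl]methanol F9 as a mixture of diastereomers. MnO2 would oxidise F9 to 13.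

## Further compounds

F1 | step 9 | 4-(benzyloxy)-2-hydroxy-5-[4-(triisopropylsilyloxy)benzoyl]benzaldehyde | O=Cc1cc(C(=O)c2ccc(O[Si](C(C)C)(C(C)C)C(C)C)cc2)c(OCc2ccccc2)cc1O
F2 | step 9 | [4-(2-bromoethyl)phenoxy]triisopropylsilane | BrCCc1ccc(O[Si](C(C)C)(C(C)C)C(C)C)cc1
F3 | step 9 | triphenyl{2-[4-(triisopropylsilyloxy)phenyl]ethyl}phosphonium bromide | [Br-].CC(C)[Si](Oc1ccc(CC[P+](c2ccccc2)(c2ccccc2)c2ccccc2)cc1)(C(C)C)C(C)C
F4 | step 9 | [2-(benzyloxy)-4-hydroxy-5-{3-[4-(triisopropylsilyloxy)phenyl]prop-1-en-1-yl}phenyl][4-(triisopropylsilyloxy)phenyl]methanone (mixture of alkene isomers) | O=C(c1ccc(O[Si](C(C)C)(C(C)C)C(C)C)cc1)c1cc(C=CCc2ccc(O[Si](C(C)C)(C(C)C)C(C)C)cc2)c(O)cc1OCc1ccccc1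
F5 | step 10 | [2-(benzyloxy)-4-hydroxy-5-{3-[4-(triisopropylsilyloxy)phenyl]propyl}phenyl][4-(triisopropylsilyloxy)phenyl]methanone | O=C(c1ccc(O[Si](C(C)C)(C(C)C)C(C)C)cc1)c1cc(CCCc2ccc(O[Si](C(C)C)(C(C)C)C(C)C)cc2)c(O)cc1OCc1ccccc1
F6 | step 10 | [2-(benzyloxy)-4-methoxy-5-{3-[4-(triisopropylsilyloxy)phenyl]propyl}phenyl][4-(triisopropylsilyloxy)phenyl]methanone | COc1cc(OCc2ccccc2)c(C(=O)c2ccc(O[Si](C(C)C)(C(C)C)C(C)C)cc2)cc1CCCc1ccc(O[Si](C(C)C)(C(C)C)C(C)C)cc1
F7 | step 11 | [2,4-dimethoxy-5-{3-[4-(triisopropylsilyloxy)phenyl]propyl}phenyl][4-(triisopropylsilyloxy)phenyl]methanone | COc1cc(OC)c(C(=O)c2ccc(O[Si](C(C)C)(C(C)C)C(C)C)cc2)cc1CCCc1ccc(O[Si](C(C)C)(C(C)C)C(C)C)cc1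
F8 | step 8 | (±)-{4-[7-(benzyloxy)-6-bromo-3,4-dihydro-2H-chromen-2-yl]phenoxy}triisopropylsilane (racemic) | Brc1cc2c(cc1OCc1ccccc1)OC(c1ccc(O[Si](C(C)C)(C(C)C)C(C)C)cc1)CC2
F9 | step 8 | {7-(benzyloxy)-2-[4-(triisopropylsilyloxy)phenyl]-3,4-dihydro-2H-chromen-6-yl}[4-(triisopropylsilyloxy)phenyl]methanol (mixture of diastereomers, each racemic) | OC(c1ccc(O[Si](C(C)C)(C(C)C)C(C)C)cc1)c1cc2c(cc1OCc1ccccc1)OC(c1ccc(O[Si](C(C)C)(C(C)C)C(C)C)cc1)CC2
A1 | alternative 1 | dimethyl 5-{5-[3-(4-benzyloxyphenyl)propyl]-2-hydroxy-4-methoxybenzoyl}-2-hydroxyisophthalate | COC(=O)c1cc(C(=O)c2cc(CCCc3ccc(OCc4ccccc4)cc3)c(OC)cc2O)cc(C(=O)OC)c1O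
A2 | alternative 1 | 6-{3-[4-(benzyloxy)phenyl]propyl}-7-methoxy-4-oxo-4H-chromene-3-carbaldehyde | O=Cc1coc2cc(OC)c(CCCc3ccc(OCc4ccccc4)cc3)cc2c1=O
A3 | alternative 1 | dimethyl 3-oxopentanedioate | COC(=O)CC(=O)CC(=O)OC
A4 | alternative 2 | racemic trans-cyclopropane {2-(benzyloxy)-5-[2-(4-benzyloxyphenyl)cyclopropyl]-4-methoxyphenyl}[4-(benzyloxy)phenyl]methanone (one enantiomer drawn) | COc1cc(OCc2ccccc2)c(C(=O)c2ccc(OCc3ccccc3)cc2)cc1[C@@H]1C[C@H]1c1ccc(OCc2ccccc2)cc1
A5 | alternative 2 | {2-(benzyloxy)-5-[(E)-2-(4-benzyloxyphenyl)ethenyl]-4-methoxyphenyl}[4-(benzyloxy)phenyl]methanone | COc1cc(OCc2ccccc2)c(C(=O)c2ccc(OCc3ccccc3)cc2)cc1/C=C/c1ccc(OCc2ccccc2)cc1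
A6 | alternative 3 | [4-(tert-butyldimethylsilyloxy)phenyl]{5-[3-(4-tert-butyldimethylsilyloxyphenyl)propyl]-2-hydroxy-4-methoxyphenyl}methanone | COc1cc(O)c(C(=O)c2ccc(O[Si](C)(C)C(C)(C)C)cc2)cc1CCCc1ccc(O[Si](C)(C)C(C)(C)C)cc1
A7 | alternative 3 | tert-butyl{4-[5,7-dimethoxy-7-(trimethylsilyloxy)hepta-4,6-dien-1-yl]phenoxy}dimethylsilane (mixture of double-bond isomers) | COC(O[Si](C)(C)C)=CC(OC)=CCCCc1ccc(O[Si](C)(C)C(C)(C)C)cc1
A8 | alternative 3 | 1-[4-(tert-butyldimethylsilyloxy)phenyl]prop-2-yn-1-one | C#CC(=O)c1ccc(O[Si](C)(C)C(C)(C)C)cc1
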